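## Retrosynthetic overview

1. Target 19 ⇐ 18 by hydrogenolysis of seven benzyl ethers.
2. 18 ⇐ 15: the upper C3–OH comes from a C3 nitro group (Nef reaction to the 3-ketone, then hydride anti to the pseudo-axial C4 aryl, giving 3,4-cis).
3. 15 ⇐ 12 + 5: the interflavan C4–C6 bond is made by 1,4-addition of the 6-lithiated lower flavan-3-ol to the (2R)-3-nitro-2H-chromene 5. The nitroalkene is an α-keto-cation (enolonium) equivalent, so the α-carbon of the latent C3 ketone is the electrophile toward an electron-rich arene carbon; addition anti to the C2 aryl sets C4.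
4. 5 and 9 ⇐ salicylaldehydes 4 and 8 + nitrostyrene 3 by one asymmetric oxa-Michael/Henry annulation. Ring order: upper ring C (step 2) and lower ring C (step 5) are both closed before the coupling; the lower one is finished to the trans-3-ol first (steps 6, 7), the upper one only after the coupling (step 9).

Assumption: the (S)-pyrrolidine catalyst of steps 2 and 5 is taken to give the (2R)-chromenes; if its sense of induction is the opposite, the (R)-catalyst is used.

Note on descriptors: flavan numbering (O1, C2, C3, C4, C4a, C5–C8, C8a) is used. C4 of the upper unit is R in the benzylated compounds 14–18 and S in 19 for the same geometry, because debenzylation changes the CIP priorities. The target is 2,3-trans-3,4-cis (4β) in the upper unit and 2,3-trans in the lower unit.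

## Route

Step 1
Reactants: 1 3,4-bis(benzyloxy)benzaldehyde; 2 nitromethane
Product: 3 (E)-1,2-bis(benzyloxy)-4-(2-nitroethenyl)benzene
Conditions: NH4OAc, AcOH, 100 °C
Reagents that add atoms: none
Why: Henry (nitroaldol) condensation with in situ dehydration gives the conjugated (E)-nitroalkene under thermodynamic control, and no stereocentre is formed.

Step 2
Reactants: 4 4-(benzyloxy)-2-hydroxybenzaldehyde; 3 (E)-1,2-bis(benzyloxy)-4-(2-nitroethenyl)benzene
Product: 5 (2R)-7-(benzyloxy)-2-[3,4-bis(benzyloxy)phenyl]-3-nitro-2H-chromene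
Conditions: (S)-1-methyl-2-[(pyrrolidin-2-yl)methylsulfanyl]-1H-imidazole (20 mol %), salicylic acid (20 mol %), DMSO, rt; recrystallisation
Reagents that add atoms: none
Why: Aminocatalytic domino oxa-Michael–Henry condensation, in which the phenol adds to the nitroalkene, the nitronate closes onto the iminium-activated aldehyde and elimination regenerates the nitroalkene; the chiral pyrrolidine controls the face of the nitrostyrene in the C–O bond-forming event and so sets C2 as R, the ee being raised by recrystallisation.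

Step 3
Reactants: 6 2,3,4-trihydroxybenzaldehyde
Product: 7 3,4-bis(benzyloxy)-2-hydroxybenzaldehyde
Conditions: BnBr (2.1 equiv), K2CO3 (2.1 equiv), DMF, 0 °C to rt
Reagents that add atoms: benzyl bromide (BrCc1ccccc1)
Why: Williamson ether synthesis in which the 2-hydroxyl, hydrogen-bonded to the formyl group, is the least nucleophilic and stays free while the 3- and 4-hydroxyls are benzylated.

Step 4
Reactants: 7 3,4-bis(benzyloxy)-2-hydroxybenzaldehyde
Product: 8 3,4-bis(benzyloxy)-5-bromo-2-hydroxybenzaldehyde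
Conditions: NBS, MeCN, 0 °C
Reagents that add atoms: N-bromosuccinimide (O=C1CCC(=O)N1Br)
Why: Electrophilic aromatic bromination goes para to the free phenol and ortho to the 4-benzyloxy group, the only doubly activated open position, which fixes the future C6 of the lower unit.

Step 5
Reactants: 8 3,4-bis(benzyloxy)-5-bromo-2-hydroxybenzaldehyde; 3 (E)-1,2-bis(benzyloxy)-4-(2-nitroethenyl)benzene
Product: 9 (2R)-7,8-bis(benzyloxy)-2-[3,4-bis(benzyloxy)phenyl]-6-bromo-3-nitro-2H-chromene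
Conditions: (S)-1-methyl-2-[(pyrrolidin-2-yl)methylsulfanyl]-1H-imidazole (20 mol %), salicylic acid (20 mol %), DMSO, rt; recrystallisation
Reagents that add atoms: none
Why: The same aminocatalytic domino oxa-Michael–Henry condensation as in step 2, with catalyst control setting C2 as R.

Step 6
Reactants: 9 (2R)-7,8-bis(benzyloxy)-2-[3,4-bis(benzyloxy)phenyl]-6-bromo-3-nitro-2H-chromene
Product: 11 (2R)-7,8-bis(benzyloxy)-2-[3,4-bis(benzyloxy)phenyl]-6-bromochroman-3-one, via sodium nitronate 10 (not isolated)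
Conditions: NaBH4, THF/MeOH, 0 °C; then aq TiCl3, NH4OAc (pH 5–6), THF, rt
Reagents that add atoms: water (O)
Why: Conjugate hydride reduction of the nitroalkene gives the nitronate, which the McMurry variant of the Nef reaction (trivalent titanium, buffered) reduces to the imine and hydrolyses to the ketone at a pH where C2 of the flavan-3-one is not epimerised.

Step 7
Reactants: 11 (2R)-7,8-bis(benzyloxy)-2-[3,4-bis(benzyloxy)phenyl]-6-bromochroman-3-one
Product: 12 (2R,3S)-7,8-bis(benzyloxy)-2-[3,4-bis(benzyloxy)phenyl]-6-bromochroman-3-ol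
Conditions: (R)-2-methyl-CBS-oxazaborolidine (20 mol %), BH3·SMe2, THF, −30 °C
Reagents that add atoms: none
Why: Corey–Bakshi–Shibata reduction, in which the catalyst binds the carbonyl anti to the branched C2 side and delivers hydride to the face that gives the 3S (2,3-trans) alcohol, overriding the weak intrinsic bias of the ketone.

Step 8
Reactants: 12 (2R,3S)-7,8-bis(benzyloxy)-2-[3,4-bis(benzyloxy)phenyl]-6-bromochroman-3-ol; 5 (2R)-7-(benzyloxy)-2-[3,4-bis(benzyloxy)phenyl]-3-nitro-2H-chromene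
Product: 15 (2R,3S)-7,8-bis(benzyloxy)-6-{(2R,3S,4R)-7-(benzyloxy)-2-[3,4-bis(benzyloxy)phenyl]-3-nitrochroman-4-yl}-2-[3,4-bis(benzyloxy)phenyl]chroman-3-ol, via dilithio aryl species 13 (not isolated), via lithium nitronate 14 (not isolated)
Conditions: t-BuLi (3.0 equiv), THF, −78 °C; then 5, THF, −78 °C; AcOH, −78 °C
Reagents that add atoms: none
Why: Bromine–lithium exchange followed by Michael-type 1,4-addition of the aryllithium to the nitroalkene, which acts as an α-keto-cation (enolonium) equivalent so that C4, the α-carbon of the latent C3 ketone, is bonded as an electrophile to the arene carbon C6 of the lower unit; the nucleophile enters anti to the pseudo-axial C2 aryl group and sets the 2,4-trans (4β) configuration, which is then locked because C4 cannot epimerise at the nitro stage, while the C3 epimers formed on protonation converge in step 9.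

Step 9
Reactants: 15 (2R,3S)-7,8-bis(benzyloxy)-6-{(2R,3S,4R)-7-(benzyloxy)-2-[3,4-bis(benzyloxy)phenyl]-3-nitrochroman-4-yl}-2-[3,4-bis(benzyloxy)phenyl]chroman-3-ol
Product: 18 (2R,3S,4R)-7-(benzyloxy)-4-{(2R,3S)-7,8-bis(benzyloxy)-2-[3,4-bis(benzyloxy)phenyl]-3-hydroxychroman-6-yl}-2-[3,4-bis(benzyloxy)phenyl]chroman-3-ol, via sodium nitronate 16 (not isolated), via flavan-3-one 17 (not isolated)
Conditions: NaOMe (1.2 equiv), MeOH/CH2Cl2, 0 °C; O3, −78 °C; Ar purge; NaBH4, −78 to −40 °C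
Reagents that add atoms: ozone ([O-][O+]=O)
Why: Oxidative Nef reaction by ozonolysis of the nitronate C=N bond at −78 °C, followed in the same flask by borohydride reduction so that the epimerisable 2,4-trans ketone is never warmed or isolated; hydride attacks anti to the pseudo-axial C4 aryl group and gives the equatorial 3-hydroxyl, cis to the C4 aryl and trans to the C2 aryl.

Step 10
Reactants: 18 (2R,3S,4R)-7-(benzyloxy)-4-{(2R,3S)-7,8-bis(benzyloxy)-2-[3,4-bis(benzyloxy)phenyl]-3-hydroxychroman-6-yl}-2-[3,4-bis(benzyloxy)phenyl]chroman-3-ol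
Product: 19 (2R,3S,4S)-2-(3,4-dihydroxyphenyl)-4-[(2R,3S)-2-(3,4-dihydroxyphenyl)-3,7,8-trihydroxychroman-6-yl]chroman-3,7-diol
Conditions: H2 (1 atm), Pd(OH)2/C, THF/MeOH, rt
Reagents that add atoms: none
Why: Catalytic hydrogenolysis cleaves the seven benzyl ethers under mild pressure, leaves the chroman C–O bonds and the interflavan C–C bond intact and touches no stereocentre.

## Compound list

1 | 3,4-bis(benzyloxy)benzaldehyde | O=Cc1ccc(OCc2ccccc2)c(OCc2ccccc2)c1 | starting material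
2 | nitromethane | C[N+](=O)[O-] | starting material
3 | (E)-1,2-bis(benzyloxy)-4-(2-nitroethenyl)benzene | [O-][N+](=O)/C=C/c1ccc(OCc2ccccc2)c(OCc2ccccc2)c1 | intermediate
4 | 4-(benzyloxy)-2-hydroxybenzaldehyde | O=Cc1ccc(OCc2ccccc2)cc1O | starting material
5 | (2R)-7-(benzyloxy)-2-[3,4-bis(benzyloxy)phenyl]-3-nitro-2H-chromene | [O-][N+](=O)C1=Cc2ccc(OCc3ccccc3)cc2O[C@@H]1c1ccc(OCc2ccccc2)c(OCc2ccccc2)c1 | intermediate
6 | 2,3,4-trihydroxybenzaldehyde | O=Cc1ccc(O)c(O)c1O | starting material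
7 | 3,4-bis(benzyloxy)-2-hydroxybenzaldehyde | O=Cc1ccc(OCc2ccccc2)c(OCc2ccccc2)c1O | intermediate
8 | 3,4-bis(benzyloxy)-5-bromo-2-hydroxybenzaldehyde | O=Cc1cc(Br)c(OCc2ccccc2)c(OCc2ccccc2)c1O | intermediate
9 | (2R)-7,8-bis(benzyloxy)-2-[3,4-bis(benzyloxy)phenyl]-6-bromo-3-nitro-2H-chromene | [O-][N+](=O)C1=Cc2cc(Br)c(OCc3ccccc3)c(OCc3ccccc3)c2O[C@@H]1c1ccc(OCc2ccccc2)c(OCc2ccccc2)c1 | intermediate
10 | sodium nitronate of (2R)-7,8-bis(benzyloxy)-2-[3,4-bis(benzyloxy)phenyl]-6-bromo-3-nitrochroman | [Na+].[O-][N+]([O-])=C1Cc2cc(Br)c(OCc3ccccc3)c(OCc3ccccc3)c2O[C@@H]1c1ccc(OCc2ccccc2)c(OCc2ccccc2)c1 | intermediate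
11 | (2R)-7,8-bis(benzyloxy)-2-[3,4-bis(benzyloxy)phenyl]-6-bromochroman-3-one | O=C1Cc2cc(Br)c(OCc3ccccc3)c(OCc3ccccc3)c2O[C@@H]1c1ccc(OCc2ccccc2)c(OCc2ccccc2)c1 | intermediate
12 | (2R,3S)-7,8-bis(benzyloxy)-2-[3,4-bis(benzyloxy)phenyl]-6-bromochroman-3-ol | O[C@H]1Cc2cc(Br)c(OCc3ccccc3)c(OCc3ccccc3)c2O[C@@H]1c1ccc(OCc2ccccc2)c(OCc2ccccc2)c1 | intermediate
13 | lithium (2R,3S)-7,8-bis(benzyloxy)-2-[3,4-bis(benzyloxy)phenyl]-6-lithiochroman-3-olate | [Li]O[C@H]1Cc2cc([Li])c(OCc3ccccc3)c(OCc3ccccc3)c2O[C@@H]1c1ccc(OCc2ccccc2)c(OCc2ccccc2)c1 | intermediate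
14 | dilithium salt (upper C3 nitronate, lower 3-olate) of the (2R,4R) adduct of 13 and 5 | [Li+].[Li+].C(c1ccccc1)Oc1ccc2c(c1)O[C@H](c1ccc(OCc3ccccc3)c(OCc3ccccc3)c1)C(=[N+]([O-])[O-])[C@H]2c1cc2c(c(OCc3ccccc3)c1OCc1ccccc1)O[C@H](c1ccc(OCc3ccccc3)c(OCc3ccccc3)c1)[C@@H]([O-])C2 | intermediate
15 | (2R,3S)-7,8-bis(benzyloxy)-6-{(2R,3S,4R)-7-(benzyloxy)-2-[3,4-bis(benzyloxy)phenyl]-3-nitrochroman-4-yl}-2-[3,4-bis(benzyloxy)phenyl]chroman-3-ol (major C3 epimer) | C(c1ccccc1)Oc1ccc2c(c1)O[C@H](c1ccc(OCc3ccccc3)c(OCc3ccccc3)c1)[C@@H]([N+](=O)[O-])[C@H]2c1cc2c(c(OCc3ccccc3)c1OCc1ccccc1)O[C@H](c1ccc(OCc3ccccc3)c(OCc3ccccc3)c1)[C@@H](O)C2 | intermediate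
16 | sodium C3 nitronate of 15 | [Na+].C(c1ccccc1)Oc1ccc2c(c1)O[C@H](c1ccc(OCc3ccccc3)c(OCc3ccccc3)c1)C(=[N+]([O-])[O-])[C@H]2c1cc2c(c(OCc3ccccc3)c1OCc1ccccc1)O[C@H](c1ccc(OCc3ccccc3)c(OCc3ccccc3)c1)[C@@H](O)C2 | intermediate
17 | (2R,4R)-7-(benzyloxy)-4-{(2R,3S)-7,8-bis(benzyloxy)-2-[3,4-bis(benzyloxy)phenyl]-3-hydroxychroman-6-yl}-2-[3,4-bis(benzyloxy)phenyl]chroman-3-one | C(c1ccccc1)Oc1ccc2c(c1)O[C@H](c1ccc(OCc3ccccc3)c(OCc3ccccc3)c1)C(=O)[C@H]2c1cc2c(c(OCc3ccccc3)c1OCc1ccccc1)O[C@H](c1ccc(OCc3ccccc3)c(OCc3ccccc3)c1)[C@@H](O)C2 | intermediate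
18 | (2R,3S,4R)-7-(benzyloxy)-4-{(2R,3S)-7,8-bis(benzyloxy)-2-[3,4-bis(benzyloxy)phenyl]-3-hydroxychroman-6-yl}-2-[3,4-bis(benzyloxy)phenyl]chroman-3-ol | C(c1ccccc1)Oc1ccc2c(c1)O[C@H](c1ccc(OCc3ccccc3)c(OCc3ccccc3)c1)[C@@H](O)[C@H]2c1cc2c(c(OCc3ccccc3)c1OCc1ccccc1)O[C@H](c1ccc(OCc3ccccc3)c(OCc3ccccc3)c1)[C@@H](O)C2 | intermediate
19 | (2R,3S,4S)-2-(3,4-dihydroxyphenyl)-4-[(2R,3S)-2-(3,4-dihydroxyphenyl)-3,7,8-trihydroxychroman-6-yl]chroman-3,7-diol | Oc1ccc2c(c1)O[C@H](c1ccc(O)c(O)c1)[C@@H](O)[C@H]2c1cc2c(c(O)c1O)O[C@H](c1ccc(O)c(O)c1)[C@@H](O)C2 | target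

## Step count and risks

Total step count: 10. Longest linear sequence: 8 steps (6 → 7 → 8 → 9 → 11 → 12 → 15 → 18 → 19; steps 3 to 10).

The three steps most likely to fail are steps 8, 9 and 7.

The coupling of step 8 can fail through the basicity or electron-transfer reactivity of the aryllithium toward the nitroalkene, or through poor facial selectivity at C4. The fallback sets out from 12 and 5 and comes back at 15. Bromide 12 is borylated (B2pin2, Pd(dppf)Cl2, KOAc, dioxane, 80 °C) to the pinacol boronate (2R,3S)-7,8-bis(benzyloxy)-2-[3,4-bis(benzyloxy)phenyl]-6-(4,4,5,5-tetramethyl-1,3,2-dioxaborolan-2-yl)chroman-3-ol F1. F1 is then added to 5 under neutral catalysis by monovalent rhodium ([Rh(OH)(cod)]2, dioxane/H2O, 50 °C), a conjugate addition of an aryl–rhodium species to the nitroalkene that again enters anti to the C2 aryl; protonation gives 15.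

Step 9 can fail if ozone attacks the electron-rich rings or if ketone 17 epimerises at C4 before it is reduced. The fallback sets out from 15 and comes back at 17. The nitro group is reduced without oxidant (SnCl2, PhSH, Et3N, rt) to the isolable, non-epimerisable ketoxime (2R,4R)-7-(benzyloxy)-4-{(2R,3S)-7,8-bis(benzyloxy)-2-[3,4-bis(benzyloxy)phenyl]-3-hydroxychroman-6-yl}-2-[3,4-bis(benzyloxy)phenyl]chroman-3-one oxime F2. F2 is cleaved with buffered aqueous TiCl3 to 17, which is reduced at once with NaBH4 to 18.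

Step 7 can fail if catalyst control does not override the substrate and the 2,3-cis alcohol dominates. The fallback sets out from 11 and comes back at 12. Ketone 11 is reduced with LiBH(s-Bu)3 at −78 °C, which reliably gives the cis alcohol (2R,3R)-7,8-bis(benzyloxy)-2-[3,4-bis(benzyloxy)phenyl]-6-bromochroman-3-ol F3. C3 is inverted by Mitsunobu esterification (4-nitrobenzoic acid, PPh3, DIAD) to (2R,3S)-7,8-bis(benzyloxy)-2-[3,4-bis(benzyloxy)phenyl]-6-bromochroman-3-yl 4-nitrobenzoate F4, and methanolysis (K2CO3, MeOH) gives 12.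

## Further compounds

F1 | step 8 | (2R,3S)-7,8-bis(benzyloxy)-2-[3,4-bis(benzyloxy)phenyl]-6-(4,4,5,5-tetramethyl-1,3,2-dioxaborolan-2-yl)chroman-3-ol | O[C@H]1Cc2cc(B3OC(C)(C)C(C)(C)O3)c(OCc3ccccc3)c(OCc3ccccc3)c2O[C@@H]1c1ccc(OCc2ccccc2)c(OCc2ccccc2)c1
F2 | step 9 | (2R,4R)-7-(benzyloxy)-4-{(2R,3S)-7,8-bis(benzyloxy)-2-[3,4-bis(benzyloxy)phenyl]-3-hydroxychroman-6-yl}-2-[3,4-bis(benzyloxy)phenyl]chroman-3-one oxime (E/Z mixture) | C(c1ccccc1)Oc1ccc2c(c1)O[C@H](c1ccc(OCc3ccccc3)c(OCc3ccccc3)c1)C(=NO)[C@H]2c1cc2c(c(OCc3ccccc3)c1OCc1ccccc1)O[C@H](c1ccc(OCc3ccccc3)c(OCc3ccccc3)c1)[C@@H](O)C2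
F3 | step 7 | (2R,3R)-7,8-bis(benzyloxy)-2-[3,4-bis(benzyloxy)phenyl]-6-bromochroman-3-ol | O[C@@H]1Cc2cc(Br)c(OCc3ccccc3)c(OCc3ccccc3)c2O[C@@H]1c1ccc(OCc2ccccc2)c(OCc2ccccc2)c1
F4 | step 7 | (2R,3S)-7,8-bis(benzyloxy)-2-[3,4-bis(benzyloxy)phenyl]-6-bromochroman-3-yl 4-nitrobenzoate | O=C(O[C@H]1Cc2cc(Br)c(OCc3ccccc3)c(OCc3ccccc3)c2O[C@@H]1c1ccc(OCc2ccccc2)c(OCc2ccccc2)c1)c1ccc([N+](=O)[O-])cc1
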